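**Plan**
1. Retrosynthetic cuts, in order: the two silyl ethers; C4–C5 (allylbarium plus enal, C5 then oxidised); C9–C10 (electrochemical union of two N-hydroxyphthalimide esters); C12–C13 (thioester plus alkylzinc); aryl–C1 (arylcopper plus prenyl bromide).
2. Forward: no ring is formed; the benzene ring comes ready-made from 2-bromo-6-methylphenol, and the chain (numbered C1 benzylic to C15 carbinol) is joined in the order C12–C13, C9–C10, C4–C5.
3. Enabling feature: the three unfunctionalised methylenes C8–C9–C10 between the C6=C7 alkene and the C11 methine. Cut at C9–C10, each side ends in a CH2–CO2H unit (a geraniol-derived 4-methylhex-4-enoic acid and a methylsuccinate-derived γ-keto acid), so both carbons can be released as primary radicals by loss of CO2.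
4. Stereochemistry: C11 (R) is bought with (R)-2-methylsuccinic acid 4-methyl ester and never meets strong base; E-C6=C7 is the geraniol alkene; E-C2=C3 comes from E-selective SeO2 oxidation of a prenyl group and a geometry-retaining allylbarium addition.
5. Protecting groups: PMB on O5 (removed oxidatively, orthogonal to silicon), TES on the C15 tertiary alcohol and TBS on the phenol (both removed by fluoride in the last step).

Key step: step 12

Remark: compound 3 is racemic at its one epoxide carbon and compound 30 is a pair of C5 epimers; both centres are destroyed later (steps 3 and 22), so neither is controlled.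

**Route**

Step 1
Reactants: 1 geraniol
Product: 2 geranyl 4-methoxybenzyl ether (1-{[(2E)-3,7-dimethylocta-2,6-dien-1-yl]oxymethyl}-4-methoxybenzene)
Conditions: NaH, PMBCl, Bu4NI (cat.), THF/DMF, 0 °C to rt
Reagents that add atoms: 4-methoxybenzyl chloride, COc1ccc(CCl)cc1
Why: Williamson etherification of the primary allylic alkoxide, chosen because a PMB ether survives peracid, periodic acid, chlorite and the reductive electrolysis and is later removed oxidatively without touching a silyl ether.

Step 2
Reactants: 2 geranyl 4-methoxybenzyl ether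
Product: 3 6,7-epoxygeranyl 4-methoxybenzyl ether (3-[(3E)-5-(4-methoxybenzyloxy)-3-methylpent-3-en-1-yl]-2,2-dimethyloxirane; racemic)
Conditions: mCPBA (1.0 equiv), CH2Cl2, −20 to 0 °C
Reagents that add atoms: 3-chloroperoxybenzoic acid, OOC(=O)c1cccc(Cl)c1
Why: Prilezhaev epoxidation goes to the remote, more electron-rich terminal alkene of the geranyl chain because the other trisubstituted alkene is deactivated by its allylic oxygen, and the new epoxide centre, formed racemic, is excised in step 3.

Step 3
Reactants: 3 6,7-epoxygeranyl 4-methoxybenzyl ether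
Product: 4 (E)-6-(4-methoxybenzyloxy)-4-methylhex-4-enal
Conditions: H5IO6, THF/Et2O, 0 °C
Reagents that add atoms: none
Why: Acid-assisted opening of the epoxide by water at its tertiary carbon followed by Malaprade glycol cleavage releases acetone and leaves the aldehyde, whose oxygen is the original epoxide oxygen, while the PMB ether and the trisubstituted alkene are inert to periodic acid at 0 °C.

Step 4
Reactants: 4 (E)-6-(4-methoxybenzyloxy)-4-methylhex-4-enal
Product: 5 (E)-6-(4-methoxybenzyloxy)-4-methylhex-4-enoic acid
Conditions: NaClO2, NaH2PO4, 2-methyl-2-butene, t-BuOH/H2O, rt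
Reagents that add atoms: sodium chlorite, [Na+].[O-]Cl=O
Why: Pinnick oxidation converts the aldehyde to the acid without touching the alkene or the PMB ether because the hypochlorous acid by-product is trapped by 2-methyl-2-butene.

Step 5
Reactants: 5 (E)-6-(4-methoxybenzyloxy)-4-methylhex-4-enoic acid
Product: 6 N-hydroxyphthalimide ester of 5 (1,3-dioxoisoindolin-2-yl (E)-6-(4-methoxybenzyloxy)-4-methylhex-4-enoate)
Conditions: N-hydroxyphthalimide, DIC, DMAP (cat.), CH2Cl2, rt
Reagents that add atoms: N-hydroxyphthalimide, ON1C(=O)c2ccccc2C1=O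
Why: Carbodiimide (Steglich-type) esterification of an unhindered primary acid gives the redox-active ester.

Step 6
Reactants: 7 3-methylbutane-1,3-diol
Product: 8 4-iodo-2-methylbutan-2-ol
Conditions: I2, PPh3, imidazole, CH2Cl2, 0 °C
Reagents that add atoms: iodine, II
Why: Appel iodination displaces only the primary alcohol, the tertiary alcohol being too hindered to be activated by the iodophosphonium salt at 0 °C.

Step 7
Reactants: 8 4-iodo-2-methylbutan-2-ol
Product: 9 triethyl[(4-iodo-2-methylbutan-2-yl)oxy]silane
Conditions: TESOTf, 2,6-lutidine, CH2Cl2, −78 to 0 °C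
Reagents that add atoms: triethylsilyl trifluoromethanesulfonate, CC[Si](CC)(CC)OS(=O)(=O)C(F)(F)F
Why: Silylation with the silyl triflate and a hindered base is the standard way to cap a tertiary alcohol, and the primary iodide is untouched.

Step 8
Reactants: 10 (R)-2-methylsuccinic acid 4-methyl ester
Product: 11 S-ethyl (2R)-4-methoxy-2-methyl-4-oxobutanethioate
Conditions: EtSH, DCC, DMAP (cat.), CH2Cl2, 0 °C to rt
Reagents that add atoms: ethanethiol, CCS
Why: Steglich thioesterification of the free acid under near-neutral conditions leaves the adjacent stereocentre and the methyl ester unchanged.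

Step 9
Reactants: 9 triethyl[(4-iodo-2-methylbutan-2-yl)oxy]silane; 11 S-ethyl (2R)-4-methoxy-2-methyl-4-oxobutanethioate
Product: 13 methyl (3R)-3,7-dimethyl-4-oxo-7-(triethylsilyloxy)octanoate, via alkylzinc iodide 12 (not isolated)
Conditions: 9, Zn (activated with BrCH2CH2Br and TMSCl), THF, 40 °C; then 11, PdCl2(PPh3)2 (5 mol%), toluene, rt; aq. NH4Cl work-up
Reagents that add atoms: none
Why: Fukuyama coupling, in which zerovalent palladium inserts into the C–S bond of the thioester and the acylpalladium is alkylated by the primary alkylzinc iodide, forms the C12–C13 bond without base, so the stereocentre next to the new ketone is not epimerised and the methyl ester is not attacked.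

Step 10
Reactants: 13 methyl (3R)-3,7-dimethyl-4-oxo-7-(triethylsilyloxy)octanoate
Product: 14 (3R)-3,7-dimethyl-4-oxo-7-(triethylsilyloxy)octanoic acid
Conditions: Me3SnOH, 1,2-dichloroethane, 80 °C; cold 0.1 M HCl work-up
Reagents that add atoms: trimethyltin hydroxide, C[Sn](C)(C)O
Why: Trimethyltin hydroxide cleaves unhindered methyl esters through a tin carboxylate under essentially neutral conditions, which avoids enolisation of the α-methyl ketone and keeps the tertiary silyl ether.

Step 11
Reactants: 14 (3R)-3,7-dimethyl-4-oxo-7-(triethylsilyloxy)octanoic acid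
Product: 15 N-hydroxyphthalimide ester of 14 (1,3-dioxoisoindolin-2-yl (3R)-3,7-dimethyl-4-oxo-7-(triethylsilyloxy)octanoate)
Conditions: N-hydroxyphthalimide, DIC, DMAP (cat.), CH2Cl2, 0 °C to rt
Reagents that add atoms: N-hydroxyphthalimide, ON1C(=O)c2ccccc2C1=O
Why: Carbodiimide esterification as in step 5, in which the stereocentre is β to the activated carboxyl and therefore cannot epimerise through a ketene or an activated-ester enolate.

Step 12
Reactants: 6 N-hydroxyphthalimide ester of (E)-6-(4-methoxybenzyloxy)-4-methylhex-4-enoic acid; 15 N-hydroxyphthalimide ester of (3R)-3,7-dimethyl-4-oxo-7-(triethylsilyloxy)octanoic acid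
Product: 16 (2E,7R)-1-(4-methoxybenzyloxy)-3,7,11-trimethyl-11-(triethylsilyloxy)dodec-2-en-8-one (the C5–C15 segment of the chain)
Conditions: 6 (3 equiv), 15 (1 equiv), NiCl2·6H2O (20 mol%), 2,2′:6′,2″-terpyridine (20 mol%), AgNO3 (0.3 equiv), Mg anode, RVC cathode, NMP, rt, constant current, undivided cell; aq. NH4Cl work-up
Reagents that add atoms: none
Why: Each N-hydroxyphthalimide ester accepts an electron (at the silver-coated cathode or from low-valent nickel) and fragments to phthalimide anion, CO2 and a primary alkyl radical; the terpyridine-ligated nickel, kept low-valent by the cathode after reduction of the divalent precatalyst NiCl2·6H2O, captures the C9 and C10 radicals in turn and forms the C9–C10 bond by reductive elimination while the Mg anode is consumed. The closest known reaction type is the nickel-electrocatalysed doubly decarboxylative cross-coupling of two alkyl N-hydroxyphthalimide esters, a controlled form of mixed Kolbe coupling that suits two unhindered primary partners such as these. No ring is closed and no stereocentre is created; C11 sits β to the C10 radical, carries no radical or anionic character at any point, and is carried through unchanged from 10. The selectivity required is cross- over homo-coupling, which is secured by using the cheap ester 6 in threefold excess, the two homodimers differing strongly in size and polarity from 16. The C9 radical is homoallylic and its 3-exo closure is reversible and unproductive, so the E-C6=C7 geometry is retained, and the competing 1,2-acyl shift of the β-keto C10 radical (a Dowd–Beckwith-type rearrangement through a cyclopropyloxy radical) is expected to be slower than capture by nickel at this catalyst loading. The ketone, the PMB ether and the tertiary silyl ether are inert because the medium contains neither base nor a carbon nucleophile.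

Step 13
Reactants: 16 (2E,7R)-1-(4-methoxybenzyloxy)-3,7,11-trimethyl-11-(triethylsilyloxy)dodec-2-en-8-one
Product: 17 (2E,7R)-1-hydroxy-3,7,11-trimethyl-11-(triethylsilyloxy)dodec-2-en-8-one
Conditions: DDQ, CH2Cl2/pH 7 phosphate buffer, 0 °C
Reagents that add atoms: none
Why: Oxidative PMB cleavage by DDQ proceeds through the benzylic oxocarbenium ion, which water hydrolyses to 4-methoxybenzaldehyde and the allylic alcohol, and the buffered medium leaves the tertiary TES ether, the ketone and its α-stereocentre alone.

Step 14
Reactants: 17 (2E,7R)-1-hydroxy-3,7,11-trimethyl-11-(triethylsilyloxy)dodec-2-en-8-one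
Product: 18 (2E,7R)-3,7,11-trimethyl-8-oxo-11-(triethylsilyloxy)dodec-2-enal
Conditions: MnO2, CH2Cl2, rt
Reagents that add atoms: none
Why: Activated MnO2 oxidises only allylic alcohols, giving the enal with retention of the E geometry under neutral conditions that cannot epimerise C11.

Step 15
Reactants: 19 2-bromo-6-methylphenol
Product: 20 2-bromo-6-methylanisole (1-bromo-2-methoxy-3-methylbenzene)
Conditions: MeI, K2CO3, acetone, reflux
Reagents that add atoms: iodomethane, CI
Why: Williamson O-methylation of the phenoxide.

Step 16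
Reactants: 20 2-bromo-6-methylanisole
Product: 22 3-bromo-4-methoxy-5-methylphenol, via aryl pinacol boronate 21 (not isolated)
Conditions: [Ir(OMe)(cod)]2 (1.5 mol%), 4,4′-di-tert-butyl-2,2′-bipyridine (3 mol%), B2pin2, THF, 80 °C; then KHSO5 (as Oxone), acetone/H2O, rt
Reagents that add atoms: potassium peroxymonosulfate KHSO5, [K+].[O-]S(=O)(=O)OO
Why: Iridium-catalysed C–H borylation is sterically controlled and takes the only ring C–H that has no ortho substituent, the one para to the methoxy group, leaving the C–Br bond intact, and the boronate is oxidised in the same flask to the phenol.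

Step 17
Reactants: 22 3-bromo-4-methoxy-5-methylphenol
Product: 23 (3-bromo-4-methoxy-5-methylphenoxy)(tert-butyl)dimethylsilane
Conditions: TBSCl, imidazole, DMF, rt
Reagents that add atoms: tert-butyldimethylsilyl chloride, CC(C)(C)[Si](C)(C)Cl
Why: Imidazole-promoted silylation of the unhindered phenol gives an aryl silyl ether that tolerates the organolithium, organocopper and organobarium steps and falls to fluoride at the end.

Step 18
Reactants: 23 (3-bromo-4-methoxy-5-methylphenoxy)(tert-butyl)dimethylsilane
Product: 26 tert-butyl[4-methoxy-3-methyl-5-(3-methylbut-2-en-1-yl)phenoxy]dimethylsilane, via aryllithium 24 (not isolated), via arylcopper 25 (not isolated)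
Conditions: n-BuLi, THF, −78 °C; CuBr·SMe2, −78 to −40 °C; prenyl bromide, −78 °C to rt
Reagents that add atoms: prenyl bromide (1-bromo-3-methylbut-2-ene), CC(C)=CCBr
Why: Bromine–lithium exchange is faster than any attack on the aryl silyl ether at −78 °C, and the derived arylcopper substitutes prenyl bromide at its primary carbon (SN2 rather than SN2′) to give the linear prenyl arene.

Step 19
Reactants: 26 tert-butyl[4-methoxy-3-methyl-5-(3-methylbut-2-en-1-yl)phenoxy]dimethylsilane
Product: 27 (E)-4-[5-(tert-butyldimethylsilyloxy)-2-methoxy-3-methylphenyl]-2-methylbut-2-en-1-ol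
Conditions: SeO2 (0.5 equiv), t-BuOOH, salicylic acid (cat.), CH2Cl2, 0 °C to rt
Reagents that add atoms: tert-butyl hydroperoxide, CC(C)(C)OO; selenium dioxide, O=[Se]=O
Why: Riley allylic oxidation in its catalytic SeO2/t-BuOOH form proceeds by ene reaction and [2,3]-sigmatropic shift at the more substituted end of the prenyl alkene and oxidises the methyl group trans to the benzylic carbon, which sets the E-C2=C3 geometry of the target.

Step 20
Reactants: 27 (E)-4-[5-(tert-butyldimethylsilyloxy)-2-methoxy-3-methylphenyl]-2-methylbut-2-en-1-ol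
Product: 28 tert-butyl{3-[(E)-4-chloro-3-methylbut-2-en-1-yl]-4-methoxy-5-methylphenoxy}dimethylsilane
Conditions: NCS, Me2S, CH2Cl2, −20 to 0 °C
Reagents that add atoms: N-chlorosuccinimide, O=C1CCC(=O)N1Cl
Why: Corey–Kim chlorination converts the primary allylic alcohol to the chloride by SN2 displacement of the alkoxysulfonium leaving group, without allylic transposition or loss of alkene geometry and under conditions neutral enough for the aryl silyl ether.

Step 21
Reactants: 28 tert-butyl{3-[(E)-4-chloro-3-methylbut-2-en-1-yl]-4-methoxy-5-methylphenoxy}dimethylsilane; 18 (2E,7R)-3,7,11-trimethyl-8-oxo-11-(triethylsilyloxy)dodec-2-enal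
Product: 30 (2E,6E,11R)-1-[5-(tert-butyldimethylsilyloxy)-2-methoxy-3-methylphenyl]-5-hydroxy-3,7,11,15-tetramethyl-15-(triethylsilyloxy)hexadeca-2,6-dien-12-one (both C5 epimers), via allylbarium chloride 29 (not isolated)
Conditions: BaI2, lithium biphenylide (LiC12H10, 2 equiv), THF, rt; 28, −78 °C; then added slowly to 18, THF, −78 °C; aq. NH4Cl work-up
Reagents that add atoms: none
Why: Allylbarium carbonyl addition, in which the allylic barium chloride formed from 28 and active barium at −78 °C keeps its E geometry, attacks through its α-carbon and adds 1,2 to the aldehyde of 18 much faster than to the more hindered and less electrophilic C12 ketone when it is dosed so that it is never in excess; the new C5 carbinol centre forms without control and is removed by the oxidation in step 22.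

Step 22
Reactants: 30 C5 carbinol (both epimers)
Product: 31 (2E,6E,11R)-1-[5-(tert-butyldimethylsilyloxy)-2-methoxy-3-methylphenyl]-3,7,11,15-tetramethyl-15-(triethylsilyloxy)hexadeca-2,6-diene-5,12-dione
Conditions: Dess–Martin periodinane, NaHCO3, CH2Cl2, 0 °C
Reagents that add atoms: none
Why: Dess–Martin oxidation converts the secondary allylic carbinol to the C5 ketone under buffered, non-enolising conditions, so the C2=C3 alkene stays out of conjugation, C11 is not epimerised and the two C5 epimers converge to one compound.

Step 23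
Reactants: 31 bis-silyl ether of the target
Product: 32 (2E,6E,11R)-15-hydroxy-1-(5-hydroxy-2-methoxy-3-methylphenyl)-3,7,11,15-tetramethylhexadeca-2,6-diene-5,12-dione
Conditions: TBAF, AcOH (1:1), THF, 0 °C to rt
Reagents that add atoms: none
Why: Fluoride cleaves the aryl silyl ether and the tertiary triethylsilyl ether by attack at silicon, and buffering with acetic acid keeps the medium too weakly basic to move the C2=C3 alkene into conjugation with the C5 ketone or to epimerise C11.

**Compound list**

1 | geraniol | CC(C)=CCC/C(C)=C/CO | starting material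
2 | geranyl 4-methoxybenzyl ether | CC(C)=CCC/C(C)=C/COCc1ccc(OC)cc1 | intermediate
3 | 6,7-epoxygeranyl 4-methoxybenzyl ether (racemic at the epoxide carbon) | CC1(C)OC1CC/C(C)=C/COCc1ccc(OC)cc1 | intermediate
4 | (E)-6-(4-methoxybenzyloxy)-4-methylhex-4-enal | O=CCC/C(C)=C/COCc1ccc(OC)cc1 | intermediate
5 | (E)-6-(4-methoxybenzyloxy)-4-methylhex-4-enoic acid | OC(=O)CC/C(C)=C/COCc1ccc(OC)cc1 | intermediate
6 | 1,3-dioxoisoindolin-2-yl (E)-6-(4-methoxybenzyloxy)-4-methylhex-4-enoate | O=C(CC/C(C)=C/COCc1ccc(OC)cc1)ON1C(=O)c2ccccc2C1=O | intermediate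
7 | 3-methylbutane-1,3-diol | CC(C)(O)CCO | starting material
8 | 4-iodo-2-methylbutan-2-ol | CC(C)(O)CCI | intermediate
9 | triethyl[(4-iodo-2-methylbutan-2-yl)oxy]silane | CC[Si](CC)(CC)OC(C)(C)CCI | intermediate
10 | (R)-2-methylsuccinic acid 4-methyl ester | COC(=O)C[C@@H](C)C(=O)O | starting material
11 | S-ethyl (2R)-4-methoxy-2-methyl-4-oxobutanethioate | COC(=O)C[C@@H](C)C(=O)SCC | intermediate
12 | [3-methyl-3-(triethylsilyloxy)butyl]zinc iodide (formed in the flask) | CC[Si](CC)(CC)OC(C)(C)CC[Zn]I | intermediate
13 | methyl (3R)-3,7-dimethyl-4-oxo-7-(triethylsilyloxy)octanoate | COC(=O)C[C@@H](C)C(=O)CCC(C)(C)O[Si](CC)(CC)CC | intermediate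
14 | (3R)-3,7-dimethyl-4-oxo-7-(triethylsilyloxy)octanoic acid | OC(=O)C[C@@H](C)C(=O)CCC(C)(C)O[Si](CC)(CC)CC | intermediate
15 | 1,3-dioxoisoindolin-2-yl (3R)-3,7-dimethyl-4-oxo-7-(triethylsilyloxy)octanoate | O=C(C[C@@H](C)C(=O)CCC(C)(C)O[Si](CC)(CC)CC)ON1C(=O)c2ccccc2C1=O | intermediate
16 | (2E,7R)-1-(4-methoxybenzyloxy)-3,7,11-trimethyl-11-(triethylsilyloxy)dodec-2-en-8-one | COc1ccc(COC/C=C(\C)CCC[C@@H](C)C(=O)CCC(C)(C)O[Si](CC)(CC)CC)cc1 | intermediate
17 | (2E,7R)-1-hydroxy-3,7,11-trimethyl-11-(triethylsilyloxy)dodec-2-en-8-one | OC/C=C(\C)CCC[C@@H](C)C(=O)CCC(C)(C)O[Si](CC)(CC)CC | intermediate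
18 | (2E,7R)-3,7,11-trimethyl-8-oxo-11-(triethylsilyloxy)dodec-2-enal | O=C/C=C(\C)CCC[C@@H](C)C(=O)CCC(C)(C)O[Si](CC)(CC)CC | intermediate
19 | 2-bromo-6-methylphenol | Cc1cccc(Br)c1O | starting material
20 | 2-bromo-6-methylanisole | COc1c(C)cccc1Br | intermediate
21 | 2-(3-bromo-4-methoxy-5-methylphenyl)-4,4,5,5-tetramethyl-1,3,2-dioxaborolane (formed in the flask) | COc1c(C)cc(B2OC(C)(C)C(C)(C)O2)cc1Br | intermediate
22 | 3-bromo-4-methoxy-5-methylphenol | COc1c(C)cc(O)cc1Br | intermediate
23 | (3-bromo-4-methoxy-5-methylphenoxy)(tert-butyl)dimethylsilane | COc1c(C)cc(O[Si](C)(C)C(C)(C)C)cc1Br | intermediate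
24 | [5-(tert-butyldimethylsilyloxy)-2-methoxy-3-methylphenyl]lithium (formed in the flask) | COc1c(C)cc(O[Si](C)(C)C(C)(C)C)cc1[Li] | intermediate
25 | [5-(tert-butyldimethylsilyloxy)-2-methoxy-3-methylphenyl]copper (formed in the flask) | COc1c(C)cc(O[Si](C)(C)C(C)(C)C)cc1[Cu] | intermediate
26 | tert-butyl[4-methoxy-3-methyl-5-(3-methylbut-2-en-1-yl)phenoxy]dimethylsilane | COc1c(C)cc(O[Si](C)(C)C(C)(C)C)cc1CC=C(C)C | intermediate
27 | (E)-4-[5-(tert-butyldimethylsilyloxy)-2-methoxy-3-methylphenyl]-2-methylbut-2-en-1-ol | COc1c(C)cc(O[Si](C)(C)C(C)(C)C)cc1C/C=C(\C)CO | intermediate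
28 | tert-butyl{3-[(E)-4-chloro-3-methylbut-2-en-1-yl]-4-methoxy-5-methylphenoxy}dimethylsilane | COc1c(C)cc(O[Si](C)(C)C(C)(C)C)cc1C/C=C(\C)CCl | intermediate
29 | {(E)-4-[5-(tert-butyldimethylsilyloxy)-2-methoxy-3-methylphenyl]-2-methylbut-2-en-1-yl}barium chloride (formed in the flask) | COc1c(C)cc(O[Si](C)(C)C(C)(C)C)cc1C/C=C(\C)C[Ba]Cl | intermediate
30 | (2E,6E,11R)-1-[5-(tert-butyldimethylsilyloxy)-2-methoxy-3-methylphenyl]-5-hydroxy-3,7,11,15-tetramethyl-15-(triethylsilyloxy)hexadeca-2,6-dien-12-one (both C5 epimers) | COc1c(C)cc(O[Si](C)(C)C(C)(C)C)cc1C/C=C(\C)CC(O)/C=C(\C)CCC[C@@H](C)C(=O)CCC(C)(C)O[Si](CC)(CC)CC | intermediate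
31 | (2E,6E,11R)-1-[5-(tert-butyldimethylsilyloxy)-2-methoxy-3-methylphenyl]-3,7,11,15-tetramethyl-15-(triethylsilyloxy)hexadeca-2,6-diene-5,12-dione | COc1c(C)cc(O[Si](C)(C)C(C)(C)C)cc1C/C=C(\C)CC(=O)/C=C(\C)CCC[C@@H](C)C(=O)CCC(C)(C)O[Si](CC)(CC)CC | intermediate
32 | (2E,6E,11R)-15-hydroxy-1-(5-hydroxy-2-methoxy-3-methylphenyl)-3,7,11,15-tetramethylhexadeca-2,6-diene-5,12-dione | COc1c(C)cc(O)cc1C/C=C(\C)CC(=O)/C=C(\C)CCC[C@@H](C)C(=O)CCC(C)(C)O | target

**Count and risks**

Total step count: 23. Longest linear sequence: 11 steps (from 1 through steps 1–5, 12–14 and 21–23; the branch from 7 through steps 6, 7, 9–14 and 21–23 is equally long).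

Steps most likely to fail:

1. Step 12. The β-keto C10 radical may rearrange by 1,2-acyl migration to the secondary C11 radical before nickel captures it, which would give a constitutional isomer and erase C11, and statistical homo-coupling may consume 15. The fallback sets out from 13 and comes back at 16; it masks the ketone so that the radical is no longer β to a carbonyl. Keto ester 13 would be ketalised with 1,2-bis(trimethylsilyloxy)ethane and catalytic TMSOTf (CH2Cl2, −78 °C) to the dioxolane methyl ester F1. LiOH in THF/H2O would then give the dioxolane acid F2, base being harmless once C11 is no longer α to a carbonyl. N-hydroxyphthalimide and DIC would give the dioxolane N-hydroxyphthalimide ester F3, and the electrolysis of step 12 with 6 would give the coupled dioxolane F4. Catalytic I2 in acetone would transfer the ketal to the solvent and return 16.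

2. Step 21. The allylbarium reagent may attack the C12 ketone as well as the aldehyde, may react through its γ-carbon, may lose its E geometry if the temperature rises, or may be quenched by proton transfer from the benzylic–allylic CH2 of another molecule. The fallback sets out from 28 and comes back at 31; a sulfone-stabilised anion replaces the barium reagent. PhSO2Na in DMF would convert 28 to the allyl sulfone F5. n-BuLi in THF at −78 °C would give the lithiated sulfone F6, which is too weakly basic to enolise the ketone and adds only to the aldehyde of 18, giving the β-hydroxy sulfone F7. Dess–Martin oxidation would give the β-keto sulfone F8, and SmI2 in THF/MeOH at −78 °C would remove the sulfonyl group to give 31.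

3. Step 23. Fluoride may promote migration of the C2=C3 alkene into conjugation with the C5 ketone, or cleavage of the hindered tertiary silyl ether may stall and force conditions that epimerise C11. The fallback sets out from 30 and comes back at 32; deprotection is moved ahead of the oxidation, when no skipped enone is present. TBAF in THF would convert 30 to the triol F9, and MnO2 in CH2Cl2 would then oxidise only the allylic C5 alcohol, leaving the tertiary alcohol and the phenol, to give 32 directly.

**Further compounds**

F1 | step 12 | C4 ethylene ketal of 13, methyl (3R)-3-{2-[3-methyl-3-(triethylsilyloxy)butyl]-1,3-dioxolan-2-yl}butanoate | COC(=O)C[C@@H](C)C1(CCC(C)(C)O[Si](CC)(CC)CC)OCCO1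
F2 | step 12 | (3R)-3-{2-[3-methyl-3-(triethylsilyloxy)butyl]-1,3-dioxolan-2-yl}butanoic acid | OC(=O)C[C@@H](C)C1(CCC(C)(C)O[Si](CC)(CC)CC)OCCO1
F3 | step 12 | N-hydroxyphthalimide ester of F2 | O=C(C[C@@H](C)C1(CCC(C)(C)O[Si](CC)(CC)CC)OCCO1)ON1C(=O)c2ccccc2C1=O
F4 | step 12 | C12 ethylene ketal of 16, 2-[(2R,6E)-8-(4-methoxybenzyloxy)-6-methyloct-6-en-2-yl]-2-[3-methyl-3-(triethylsilyloxy)butyl]-1,3-dioxolane | COc1ccc(COC/C=C(\C)CCC[C@@H](C)C2(CCC(C)(C)O[Si](CC)(CC)CC)OCCO2)cc1
F5 | step 21 | tert-butyl{4-methoxy-3-methyl-5-[(E)-3-methyl-4-(phenylsulfonyl)but-2-en-1-yl]phenoxy}dimethylsilane | COc1c(C)cc(O[Si](C)(C)C(C)(C)C)cc1C/C=C(\C)CS(=O)(=O)c1ccccc1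
F6 | step 21 | α-lithio derivative of F5 (formed in the flask) | COc1c(C)cc(O[Si](C)(C)C(C)(C)C)cc1C/C=C(\C)C([Li])S(=O)(=O)c1ccccc1
F7 | step 21 | 4-phenylsulfonyl derivative of 30 (β-hydroxy sulfone, mixture at C4 and C5) | COc1c(C)cc(O[Si](C)(C)C(C)(C)C)cc1C/C=C(\C)C(C(O)/C=C(\C)CCC[C@@H](C)C(=O)CCC(C)(C)O[Si](CC)(CC)CC)S(=O)(=O)c1ccccc1
F8 | step 21 | 4-phenylsulfonyl derivative of 31 (β-keto sulfone, mixture at C4) | COc1c(C)cc(O[Si](C)(C)C(C)(C)C)cc1C/C=C(\C)C(C(=O)/C=C(\C)CCC[C@@H](C)C(=O)CCC(C)(C)O[Si](CC)(CC)CC)S(=O)(=O)c1ccccc1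
F9 | step 23 | (2E,6E,11R)-5,15-dihydroxy-1-(5-hydroxy-2-methoxy-3-methylphenyl)-3,7,11,15-tetramethylhexadeca-2,6-dien-12-one (both C5 epimers) | COc1c(C)cc(O)cc1C/C=C(\C)CC(O)/C=C(\C)CCC[C@@H](C)C(=O)CCC(C)(C)O
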